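**Plan**
Locants: benzene ring C1 (OH between the two carbon substituents), C2 (side chain), C4 (OH), C6 (CH3). The side chain runs from C1' (benzylic CH2) to C16' (CH2OH), with the carbinol at C5'.
Cuts, in retrosynthetic order: first the three acyl masks (two aryl acetates and the C16' ethyl ester, all removed by one hydride step). Then aryl C2–C1' and C4'–C5' are cut together, and last C14'=C15'.
Enabling feature: C1'–C4' plus the methyl on C3', held between ring carbon C2 and carbinol carbon C5', are one intact isoprene molecule. It carries a carbon substituent on each terminus and keeps its remaining double bond in the middle, which is the pattern left by a nickel-mediated aldehyde/1,3-diene/aryl-metal union.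
Forward: farnesyl acetate is trimmed at its isopropylidene end and re-extended to a Z-enoate enal (C5'–C16'). 2-Bromo-6-methylphenol is taken through the quinone and the hydroquinone diacetate to an aryl boronate. Enal, isoprene and boronate are then joined in one operation, and one global reduction finishes the route. No ring is built, since the benzene ring is bought.
Stereochemistry: C5' (R) comes from the chiral ligand on nickel in the key step, and C2'=C3' (E) from the same step. C6'=C7' and C10'=C11' (E) come with farnesyl acetate. C14'=C15' (Z, CH2OH cis to the chain) comes from a Still–Gennari olefination.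

Key step: step 9

Assumption: the sense of induction of the phosphoramidite ligand in the key step cannot be derived safely from a model. The route is written for the ligand antipode that gives (5'R), to be confirmed by Mosher ester analysis of the coupling product.

Step 1
Reactants: 1 (2E,6E)-farnesyl acetate
Product: 2 (2E,6E)-10-bromo-11-hydroxy-3,7,11-trimethyldodeca-2,6-dien-1-yl acetate (racemic)
Conditions: NBS (1.1 equiv), THF/H2O, 0 °C
Reagents that add atoms: N-bromosuccinimide O=C1CCC(=O)N1Br; water O
Why: Terminal-selective bromohydrin formation of a polyprenyl chain in aqueous medium, in which the exposed isopropylidene olefin reacts first, the C2=C3 olefin is deactivated by the allylic acetate and water opens the bromonium ion at the tertiary carbon; the new centre is racemic and is erased in step 3.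

Step 2
Reactants: 2 bromohydrin acetate
Product: 4 (2E,6E)-10,11-epoxyfarnesol (racemic), via 10,11-epoxyfarnesyl acetate 3 (not isolated)
Conditions: K2CO3, MeOH, 20 °C
Reagents that add atoms: none
Why: Base-induced 3-exo-tet closure of the bromohydrin (intramolecular Williamson reaction) and transesterification of the allylic acetate with methanol run in the same flask, so the acetate that steered step 1 is removed at no extra cost.

Step 3
Reactants: 4 (2E,6E)-10,11-epoxyfarnesol
Product: 6 (4E,8E)-10-hydroxy-4,8-dimethyldeca-4,8-dienal, via 10,11-dihydroxy-10,11-dihydrofarnesol 5 (not isolated)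
Conditions: H5IO6 (1.2 equiv), THF/H2O, 0 °C
Reagents that add atoms: none
Why: Periodic acid hydrolyses the trisubstituted epoxide (water enters at the tertiary carbon) and cleaves the glycol at once (Malaprade cleavage), which removes the racemic centre and expels the isopropylidene carbons, while the weak, cold acid should spare the primary allylic alcohol.

Step 4
Reactants: 6 (4E,8E)-10-hydroxy-4,8-dimethyldeca-4,8-dienal; 7 ethyl 2-[bis(2,2,2-trifluoroethoxy)phosphoryl]propanoate
Product: 8 ethyl (2Z,6E,10E)-12-hydroxy-2,6,10-trimethyldodeca-2,6,10-trienoate
Conditions: 7, KN(SiMe3)2, 18-crown-6, THF, −78 °C; then 6, −78 °C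
Reagents that add atoms: none
Why: Still–Gennari olefination, in which the electron-poor phosphonate with a dissociated potassium ion eliminates from the kinetic adduct faster than the adduct reverts and should therefore give the Z-trisubstituted enoate (ester cis to the chain); the stabilised carbanion is too weak a base to be quenched by the free alcohol.

Step 5
Reactants: 8 ethyl (2Z,6E,10E)-12-hydroxy-2,6,10-trimethyldodeca-2,6,10-trienoate
Product: 9 ethyl (2Z,6E,10E)-2,6,10-trimethyl-12-oxododeca-2,6,10-trienoate
Conditions: activated MnO2 (excess), CH2Cl2, 20 °C
Reagents that add atoms: none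
Why: Chemoselective allylic alcohol oxidation on MnO2 should stop at the E-enal and leave the enoate and the isolated olefins untouched.

Step 6
Reactants: 10 2-bromo-6-methylphenol
Product: 11 2-bromo-6-methyl-1,4-benzoquinone
Conditions: (KSO3)2NO (2.5 equiv), KH2PO4 buffer, H2O/acetone, 20 °C
Reagents that add atoms: potassium nitrosodisulfonate [K+].[K+].[O]N(S(=O)(=O)[O-])S(=O)(=O)[O-]
Why: Teuber reaction, in which two equivalents of the nitrosodisulfonate radical take the phenol through its phenoxyl radical to the quinone, and the para position is the only one open because both ortho positions are substituted.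

Step 7
Reactants: 11 2-bromo-6-methyl-1,4-benzoquinone
Product: 13 2-bromo-6-methylbenzene-1,4-diyl diacetate, via 2-bromo-6-methylhydroquinone 12 (not isolated)
Conditions: Zn dust, Ac2O, AcOH, NaOAc, 25 to 60 °C
Reagents that add atoms: acetic anhydride CC(=O)OC(C)=O
Why: Reductive acetylation of a quinone, in which zinc reduces the quinone and the hydroquinone is trapped at once as the air-stable diacetate, while the aryl bromide is inert to zinc under these conditions.

Step 8
Reactants: 13 2-bromo-6-methylbenzene-1,4-diyl diacetate
Product: 14 2-(5,5-dimethyl-1,3,2-dioxaborinan-2-yl)-6-methylbenzene-1,4-diyl diacetate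
Conditions: bis(neopentyl glycolato)diboron (1.2 equiv), PdCl2(dppf) (3 mol %), KOAc (3 equiv), 1,4-dioxane, 85 °C
Reagents that add atoms: bis(neopentyl glycolato)diboron CC1(C)COB(OC1)B1OCC(C)(C)CO1
Why: Miyaura borylation (oxidative addition of zerovalent palladium to C–Br, acetate-assisted transfer of boron, reductive elimination), in which KOAc is too weak a base to cleave the aryl acetates and the slim neopentyl glycol ester is chosen for easy transfer of its aryl group to nickel in step 9.

Step 9
Reactants: 9 ethyl (2Z,6E,10E)-2,6,10-trimethyl-12-oxododeca-2,6,10-trienoate; 14 aryl neopentyl glycol boronate; 15 isoprene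
Product: 17 ethyl (2Z,6E,10E,12R,14E)-16-(2,5-diacetoxy-3-methylphenyl)-12-hydroxy-2,6,10,14-tetramethylhexadeca-2,6,10,14-tetraenoate, via O-boryl ether 16 (not isolated)
Conditions: Ni(cod)2 (10 mol %), N,N-dimethyl-(1,1'-spirobiindane-7,7'-diyl) phosphoramidite (12 mol %, of the handedness that gives 5'R), 15 (5 equiv), 14 (1.5 equiv), THF, 25 °C, sealed vessel, argon; then aq. NH4Cl
Reagents that add atoms: none
Why: Proposed new method: zerovalent nickel carrying one chiral phosphoramidite binds the formyl group of 9 and s-trans isoprene and couples them oxidatively, aldehyde carbon to the CH2 terminus next to the methyl-bearing carbon (largest HOMO coefficient, most substituted allyl unit), to an alkoxy(η3-allyl) complex of divalent nickel; the Ni–O bond then exchanges with the B–aryl bond of 14 (oxygen to boron, aryl to nickel), and reductive elimination at the free CH2 end of the allyl unit forms the aryl C2–C1' bond, releases 16 and returns zerovalent nickel. The closest known reaction types are the racemic nickel-catalysed three-component connection of aldehydes, 1,3-dienes and arylzinc or arylboron reagents and the enantioselective phosphoramidite–nickel reductive coupling of dienes with aldehydes, and the new element is their merger on isoprene and a β,β-disubstituted enal. No ring of the product is closed, the five-membered oxanickelacycle being only a transient of the catalytic cycle. The C5' centre is created in the oxidative coupling and its configuration is controlled solely by the ligand, which decides the aldehyde face that meets the diene; nothing later in the cycle touches this carbon. The C2'=C3' olefin should come out E because the s-trans diene places the CH2–C5' branch syn and the methyl group anti on the allyl unit, an arrangement that cannot easily invert since that would need nickel σ-bound to a tertiary carbon, and arylation is 1,4 because the other allyl terminus is fully substituted. The step needs attack at the formyl carbon in preference to conjugate arylation, direct aryl transfer, the enoate and the aryl acetates, which is secured by the β,β-disubstituted enal terminus, the excess of diene, the hindered trisubstituted enoate and the low temperature at which aryl C–O bonds do not add to nickel.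

Step 10
Reactants: 17 coupled hydroxy ester diacetate
Product: 18 (2Z,6E,10E,12R,14E)-16-(2,5-dihydroxy-3-methylphenyl)-2,6,10,14-tetramethylhexadeca-2,6,10,14-tetraene-1,12-diol (target)
Conditions: i-Bu2AlH (12 equiv), CH2Cl2, −78 to 0 °C, argon; degassed aq. potassium sodium tartrate containing Na2S2O4
Reagents that add atoms: none
Why: Hydride reduction of esters, in which i-Bu2AlH takes the Z-enoate to the allylic alcohol by 1,2-reduction without touching olefin geometry or C5' and cleaves both aryl acetates reductively, so all three masked hydroxyl groups are released in one operation (any acetyl migration in step 9 is erased here as well).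

**Compound list**
1 | (2E,6E)-farnesyl acetate | CC(C)=CCC/C(C)=C/CC/C(C)=C/COC(C)=O | starting material
2 | (2E,6E)-10-bromo-11-hydroxy-3,7,11-trimethyldodeca-2,6-dien-1-yl acetate (racemic) | CC(C)(O)C(Br)CC/C(C)=C/CC/C(C)=C/COC(C)=O | intermediate
3 | (2E,6E)-10,11-epoxyfarnesyl acetate (racemic, not isolated) | CC1(C)OC1CC/C(C)=C/CC/C(C)=C/COC(C)=O | intermediate
4 | (2E,6E)-10,11-epoxyfarnesol (racemic) | CC1(C)OC1CC/C(C)=C/CC/C(C)=C/CO | intermediate
5 | (2E,6E)-10,11-dihydroxy-10,11-dihydrofarnesol (racemic, not isolated) | CC(C)(O)C(O)CC/C(C)=C/CC/C(C)=C/CO | intermediate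
6 | (4E,8E)-10-hydroxy-4,8-dimethyldeca-4,8-dienal | O=CCC/C(C)=C/CC/C(C)=C/CO | intermediate
7 | ethyl 2-[bis(2,2,2-trifluoroethoxy)phosphoryl]propanoate | CCOC(=O)C(C)P(=O)(OCC(F)(F)F)OCC(F)(F)F | starting material
8 | ethyl (2Z,6E,10E)-12-hydroxy-2,6,10-trimethyldodeca-2,6,10-trienoate | CCOC(=O)/C(C)=C\CC/C(C)=C/CC/C(C)=C/CO | intermediate
9 | ethyl (2Z,6E,10E)-2,6,10-trimethyl-12-oxododeca-2,6,10-trienoate | CCOC(=O)/C(C)=C\CC/C(C)=C/CC/C(C)=C/C=O | intermediate
10 | 2-bromo-6-methylphenol | Cc1cccc(Br)c1O | starting material
11 | 2-bromo-6-methyl-1,4-benzoquinone | CC1=CC(=O)C=C(Br)C1=O | intermediate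
12 | 2-bromo-6-methylhydroquinone (not isolated) | Cc1cc(O)cc(Br)c1O | intermediate
13 | 2-bromo-6-methylbenzene-1,4-diyl diacetate | CC(=O)Oc1cc(C)c(OC(C)=O)c(Br)c1 | intermediate
14 | 2-(5,5-dimethyl-1,3,2-dioxaborinan-2-yl)-6-methylbenzene-1,4-diyl diacetate | CC(=O)Oc1cc(C)c(OC(C)=O)c(B2OCC(C)(C)CO2)c1 | intermediate
15 | isoprene | C=CC(C)=C | starting material
16 | O-(5,5-dimethyl-1,3,2-dioxaborinan-2-yl) ether of 17 (not isolated) | CCOC(=O)/C(C)=C\CC/C(C)=C/CC/C(C)=C/[C@H](OB1OCC(C)(C)CO1)C/C(C)=C/Cc1cc(OC(C)=O)cc(C)c1OC(C)=O | intermediate
17 | ethyl (2Z,6E,10E,12R,14E)-16-(2,5-diacetoxy-3-methylphenyl)-12-hydroxy-2,6,10,14-tetramethylhexadeca-2,6,10,14-tetraenoate | CCOC(=O)/C(C)=C\CC/C(C)=C/CC/C(C)=C/[C@H](O)C/C(C)=C/Cc1cc(OC(C)=O)cc(C)c1OC(C)=O | intermediate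
18 | (2Z,6E,10E,12R,14E)-16-(2,5-dihydroxy-3-methylphenyl)-2,6,10,14-tetramethylhexadeca-2,6,10,14-tetraene-1,12-diol | C/C(=C/CC/C(C)=C/CC/C(C)=C/[C@H](O)C/C(C)=C/Cc1cc(O)cc(C)c1O)CO | target

Total step count: 10. Longest linear sequence: 7 steps (steps 1–5, 9, 10).

**Steps most likely to fail**

1. Step 9. Several things may go wrong:
- poor facial selectivity at the formyl group under the chiral ligand;
- erosion of the E geometry if the diene reacts through its s-cis form;
- slow transfer of the ortho-substituted aryl group from boron to nickel, so that diene oligomerisation or direct aryl transfer to the aldehyde takes over.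

   The fallback uses known chemistry, sets out from 9, 14 and 15 and comes back at 17. The three components are joined without asymmetric induction under the established racemic conditions for aldehyde/diene/arylboron unions (Ni(cod)2, PPh3, THF, 25 °C). This gives the racemic O-boryl ether F1 and, after aqueous work-up, the racemic alcohol F2. Dess–Martin oxidation buffered with NaHCO3 gives the dienone F3. Corey–Bakshi–Shibata reduction then follows, with (S)-1-methyl-3,3-diphenyl-tetrahydropyrrolo[1,2-c][1,3,2]oxazaborole and catecholborane in toluene at −78 °C. With the alkenyl branch acting as the large group, it should deliver the 12R alcohol 17. The stereocentre then comes from a reagent-controlled ketone reduction and not from the coupling.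

2. Step 10. Air oxidation of the free hydroquinone may occur during the slightly basic aluminium work-up, and the polar tetraol may be held back on aluminium salts. The fallback sets out from 17 and comes back at 18. The reduction is run as before, but the crude product is deliberately oxidised with Ag2O in Et2O to the robust quinone F4, which can be chromatographed in air. Shaking F4 in Et2O with aqueous Na2S2O4 under argon then releases 18 in a neutral operation that needs only phase separation.

3. Step 6. One-electron oxidation of the bromine-deactivated phenol may be sluggish, and the nitrosodisulfonate radical may decay before conversion is complete. The fallback sets out from 10 and comes back at 11. Bromination with Br2 in AcOH at the open para position gives 2,4-dibromo-6-methylphenol F5. Oxidation with CrO3 in aqueous AcOH at 60 °C then displaces the para bromine oxidatively and gives 11. The para position is thus activated by a leaving group and the radical oxidant is avoided.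

**Further compounds**
F1 | step 9 | racemic O-(5,5-dimethyl-1,3,2-dioxaborinan-2-yl) ether of F2 | CCOC(=O)/C(C)=C\CC/C(C)=C/CC/C(C)=C/C(OB1OCC(C)(C)CO1)C/C(C)=C/Cc1cc(OC(C)=O)cc(C)c1OC(C)=O
F2 | step 9 | racemic ethyl (2Z,6E,10E,14E)-16-(2,5-diacetoxy-3-methylphenyl)-12-hydroxy-2,6,10,14-tetramethylhexadeca-2,6,10,14-tetraenoate | CCOC(=O)/C(C)=C\CC/C(C)=C/CC/C(C)=C/C(O)C/C(C)=C/Cc1cc(OC(C)=O)cc(C)c1OC(C)=O
F3 | step 9 | ethyl (2Z,6E,10E,14E)-16-(2,5-diacetoxy-3-methylphenyl)-2,6,10,14-tetramethyl-12-oxohexadeca-2,6,10,14-tetraenoate | CCOC(=O)/C(C)=C\CC/C(C)=C/CC/C(C)=C/C(=O)C/C(C)=C/Cc1cc(OC(C)=O)cc(C)c1OC(C)=O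
F4 | step 10 | 2-[(2E,5R,6E,10E,14Z)-5,16-dihydroxy-3,7,11,15-tetramethylhexadeca-2,6,10,14-tetraen-1-yl]-6-methyl-1,4-benzoquinone | C/C(=C/CC/C(C)=C/CC/C(C)=C/[C@H](O)C/C(C)=C/CC1=CC(=O)C=C(C)C1=O)CO
F5 | step 6 | 2,4-dibromo-6-methylphenol | Cc1cc(Br)cc(Br)c1O
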